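## Retrosynthetic overview

- **Feature.** In the ten-membered ring C1–C10, C3–C4 is the only CH2–CH2 edge, C2 bears oxygen, and C5(=C16)–C6–C7 has the carbon pattern of an allene. A temporary C2–C7 bond therefore folds that ring into ring B (C1, C2, C7, C8, C9, C10) of a trans-decalin with vinyl on C2 and allenyl on C7.
- **Key disconnection.** Make C4–C5 and break C2–C7 by anionic oxy-Cope ring expansion of that 2-vinyl-7-allenyl decalin-2-ol.
- **Ring A first.** Benzoic acid → 4,4-disubstituted cyclohexadienone → Rh-catalysed desymmetrising vinyl addition (C1, C10) → epoxide, enolate and Wharton chemistry for the C11, C12 and C14 oxygens.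
- **Ring B second.** Sakurai allylation with an allylsilane from the Roche ester (C7, C8, C17–C19), ring-closing metathesis to C8=C9, epoxide hydrolysis (C8, C9 oxygens), radical allenylation at C7, vinyl addition at C2.
- **Ten-membered ring third, then the end game.** Evans–Tishchenko reduction (C2–OH, C14–OAc), C6=C7 epoxide → chlorohydrin, γ-lactone, spiro-epoxide and acetates last.

Key step: step 27

**Remarks**
- Briarane numbering is used throughout; β is the face of the C15 methyl, α the opposite face.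
- The (S)-Roche ester is used, because its ester carbon becomes C8 and C17 then has the configuration of the target.
- The C2 carbinol centre in 25 and 26 is not controlled and is removed in step 20, so it is written without a descriptor; the hemiacetal carbon of 45 likewise.
- Simple alkoxide salts of a reactant are not numbered, except in the key step.
- Triphenyl(prop-2-yn-1-yl)stannane is a known reagent, made from propargyl bromide and Ph3SnCl.

## Route

Step 1
Reactants: 1 benzoic acid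
Product: 3 1-methylcyclohexa-2,5-diene-1-carboxylic acid, via dilithium dienide carboxylate 2 (not isolated)
Conditions: Li, NH3(l), THF, −78 °C; then MeI; HCl work-up
Reagents that add atoms: iodomethane CI; lithium [Li] (counter-ions of 2 only)
Why: Birch reductive alkylation: the dissolving metal gives the 1,4-dihydro dianion, which is methylated at the carboxylate-bearing carbon (future C1).

Step 2
Reactants: 3 diene acid
Product: 4 (1-methylcyclohexa-2,5-dien-1-yl)methanol
Conditions: LiAlH4, THF, 0 °C → rt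
Reagents that add atoms: none
Why: Hydride reduction of the acid to the primary alcohol (future C2); the isolated alkenes are inert.

Step 3
Reactants: 4 dienyl methanol
Product: 5 TBDPS ether of 4
Conditions: TBDPSCl, imidazole, DMF, rt
Reagents that add atoms: tert-butylchlorodiphenylsilane CC(C)(C)[Si](Cl)(c1ccccc1)c1ccccc1
Why: Silylation of the primary alcohol gives a bulky group that later directs the facial course of step 5.

Step 4
Reactants: 5 silyl ether
Product: 6 4-[(tert-butyldiphenylsilyloxy)methyl]-4-methylcyclohexa-2,5-dien-1-one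
Conditions: CrO3 (10 mol %), t-BuOOH, CH2Cl2, rt
Reagents that add atoms: tert-butyl hydroperoxide CC(C)(C)OO
Why: Chromium-catalysed allylic oxidation of the only (doubly allylic) CH2 gives the cross-conjugated dienone, which cannot aromatise because C1 is quaternary.

Step 5
Reactants: 6 dienone
Product: 7 4-[(TBDPS-oxy)methyl]-4-methyl-5-vinylcyclohex-2-en-1-one (vinyl cis to methyl)
Conditions: CH2=CHBF3K, [Rh(cod)2]BF4 (3 mol %), (R)-BINAP (3.3 mol %), Et3N, PhMe/H2O, 25 °C
Reagents that add atoms: potassium vinyltrifluoroborate [K+].C=C[B-](F)(F)F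
Why: Hayashi–Miyaura asymmetric 1,4-addition desymmetrises the two enantiotopic enone arms; the catalyst chooses the arm (C10, and with it C1), vinyl adds anti to the bulky CH2OTBDPS group, and (R)-BINAP is the ligand expected from the usual facial model for rhodium–BINAP additions.

Step 6
Reactants: 7 vinyl enone
Product: 8 13α,14α-epoxy ketone
Conditions: 30% H2O2, NaOH (0.3 equiv), MeOH, 0 °C
Reagents that add atoms: hydrogen peroxide OO
Why: Weitz–Scheffer epoxidation: in the half-chair with CH2OTBDPS and vinyl equatorial, hydroperoxide adds to C14 axially, anti to the axial C15 methyl and trans to the C10 vinyl, so the epoxide (and the C14–O bond) is α.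

Step 7
Reactants: 8 epoxy ketone
Product: 10 C11-(PMB-oxymethyl) epoxy ketone, via lithium enolate 9 (not isolated)
Conditions: LiN(iPr)2, THF, −78 °C; then PMBOCH2Cl, −78 → −40 °C
Reagents that add atoms: 4-methoxybenzyl chloromethyl ether COc1ccc(COCCl)cc1; lithium diisopropylamide [Li+].CC(C)[N-]C(C)C (lithium of 9 only)
Why: Enolate alkylation at C11, the only enolisable position, brings in C20 anti to the C10 vinyl; the C11 configuration is reset in step 8.

Step 8
Reactants: 10 alkylated epoxy ketone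
Product: 12 11α-hydroxy epoxy ketone, via potassium enolate 11 (not isolated)
Conditions: KN(SiMe3)2, THF, −78 °C; then 2-(phenylsulfonyl)-3-phenyloxaziridine; sat. NH4Cl
Reagents that add atoms: 2-(phenylsulfonyl)-3-phenyloxaziridine O=S(=O)(c1ccccc1)N1OC1c1ccccc1; potassium hexamethyldisilazide [K+].C[Si](C)(C)[N-][Si](C)(C)C (potassium of 11 only)
Why: Davis enolate hydroxylation: oxygen enters the tetrasubstituted enolate anti to the adjacent β-vinyl group and away from the β-methyl on C1, giving C11–OH α and C20 β.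

Step 9
Reactants: 12 hydroxy epoxy ketone
Product: 14 ring A 12-ene-11α,14α-diol, via epoxy hydrazone 13 (not isolated)
Conditions: N2H4·H2O, AcOH (cat.), MeOH, 0 °C → rt
Reagents that add atoms: none
Why: Wharton transposition: the hydrazone fragments with loss of N2 to the allylic alcohol, and the C14–O bond of the epoxide is kept, so C14–OH is α.

Step 10
Reactants: 14 diol
Product: 15 14-PMB ether
Conditions: NaH (1.1 equiv), PMBCl, Bu4NI (cat.), THF/DMF, 0 °C
Reagents that add atoms: 4-methoxybenzyl chloride COc1ccc(CCl)cc1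
Why: Williamson etherification at the secondary allylic alkoxide; the hindered tertiary C11–OH stays free.

Step 11
Reactants: 15 PMB ether
Product: 16 12α,13α-epoxide
Conditions: VO(acac)2 (5 mol %), t-BuOOH, CH2Cl2, 0 °C
Reagents that add atoms: tert-butyl hydroperoxide CC(C)(C)OO
Why: Hydroxyl-directed epoxidation: the tertiary allylic C11–OH (α) binds vanadium and delivers oxygen to the α face of C12=C13, and the undirected vinyl group is left alone.

Step 12
Reactants: 16 epoxy alcohol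
Product: 17 11α,12α-diol
Conditions: LiAlH4, THF, 0 °C
Reagents that add atoms: none
Why: SN2 hydride opening at C13, remote from the fully substituted C11 and the trans-diaxial mode, keeps the oxygen on C12 with α configuration.

Step 13
Reactants: 17 diol
Product: 18 11,12-bis-MOM ether
Conditions: MOMCl, iPr2NEt, Bu4NI, ClCH2CH2Cl, 50 °C
Reagents that add atoms: chloromethyl methyl ether COCCl
Why: Forcing MOM etherification covers the secondary and the tertiary hydroxyl with groups that cannot migrate to an alkoxide later.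

Step 14
Reactants: 18 silyl ether
Product: 19 C2 primary alcohol
Conditions: Bu4NF, THF, rt
Reagents that add atoms: none
Why: Fluoride cleaves the only silyl ether.

Step 15
Reactants: 19 alcohol
Product: 20 ring A aldehyde (C2 = CHO)
Conditions: Dess–Martin periodinane, NaHCO3, CH2Cl2, rt
Reagents that add atoms: none
Why: Mild oxidation to the neopentyl aldehyde, which has no α-hydrogen and cannot epimerise.

Step 16
Reactants: 21 methyl (S)-3-hydroxy-2-methylpropanoate
Product: 22 its TBDPS ether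
Conditions: TBDPSCl, imidazole, DMF, rt
Reagents that add atoms: tert-butylchlorodiphenylsilane CC(C)(C)[Si](Cl)(c1ccccc1)c1ccccc1
Why: Standard silylation; the stereocentre (future C17) is untouched.

Step 17
Reactants: 22 silyl ester
Product: 24 (R)-allylsilane, via bis(silylmethyl) carbinol 23 (not isolated)
Conditions: Me3SiCH2MgCl (3 equiv), CeCl3, THF, −78 °C → rt; then SiO2, CH2Cl2
Reagents that add atoms: (trimethylsilyl)methylmagnesium chloride C[Si](C)(C)C[Mg]Cl
Why: The organocerium adds twice to the ester without enolising the α-centre, and Peterson elimination of the carbinol gives the 2-substituted allylsilane; the ester carbon becomes C8.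

Step 18
Reactants: 20 ring A aldehyde; 24 allylsilane
Product: 25 homoallylic alcohol (C2 carbinol; C7, C8 and the C17–C19 chain attached)
Conditions: BF3·OEt2, CH2Cl2, −78 °C
Reagents that add atoms: none
Why: Hosomi–Sakurai allylation forms C2–C7; the new C2 carbinol centre is not controlled and is erased in step 20.

Step 19
Reactants: 25 diene alcohol
Product: 26 trans-decalin 8-en-2-ol
Conditions: second-generation Grubbs catalyst (H2IMes)(PCy3)Cl2Ru=CHPh (5 mol %), CH2Cl2, 40 °C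
Reagents that add atoms: none
Why: Ring-closing metathesis of the C10 vinyl group with the 1,1-disubstituted alkene closes ring B as a trisubstituted cyclohexene; the trans ring fusion follows from the trans C2 and C9 arms set in step 5.

Step 20
Reactants: 26 decalinol
Product: 27 trans-decalin 8-en-2-one
Conditions: Dess–Martin periodinane, NaHCO3, CH2Cl2, rt
Reagents that add atoms: none
Why: Oxidation of the secondary alcohol gives the C2 ketone and removes the uncontrolled centre.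

Step 21
Reactants: 27 enone (β,γ)
Product: 28 8α,9α-epoxide
Conditions: mCPBA, NaHCO3, CH2Cl2, 0 °C
Reagents that add atoms: 3-chloroperbenzoic acid OOC(=O)c1cccc(Cl)c1
Why: Prilezhaev epoxidation of the only alkene from the α face, because the β face of C8=C9 is screened by the axial C15 methyl.

Step 22
Reactants: 28 epoxy ketone
Product: 29 8α,9β-diol
Conditions: HClO4 (cat.), THF/H2O, 0 °C
Reagents that add atoms: water O
Why: Fürst–Plattner trans-diaxial opening: water attacks secondary C9 from the β face, so C8–OH is α-axial and C9–OH is β-axial.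

Step 23
Reactants: 29 diol
Product: 30 8,9-bis-MOM ether
Conditions: MOMCl, iPr2NEt, Bu4NI, ClCH2CH2Cl, 45 °C
Reagents that add atoms: chloromethyl methyl ether COCCl
Why: MOM etherification of the secondary and tertiary hydroxyls under weakly basic conditions that do not enolise the ketone.

Step 24
Reactants: 30 ketone
Product: 32 7α-bromo ketone, via trimethylsilyl enol ether 31 (not isolated)
Conditions: LiN(SiMe3)2, Me3SiCl, THF, −78 °C; then NBS, −78 → 0 °C
Reagents that add atoms: N-bromosuccinimide O=C1CCC(=O)N1Br; chlorotrimethylsilane C[Si](C)(C)Cl (silicon of 31 only)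
Why: C7 is the only enolisable position; the silyl enol ether is brominated there, and the configuration of the bromide does not matter.

Step 25
Reactants: 32 bromo ketone
Product: 33 7α-allenyl ketone
Conditions: HC≡CCH2SnPh3 (3 equiv), AIBN (cat.), PhH, 80 °C
Reagents that add atoms: triphenyl(prop-2-yn-1-yl)stannane C#CC[Sn](c1ccccc1)(c1ccccc1)c1ccccc1
Why: Radical chain SH2′ allenyl transfer: the C7 radical adds to the alkyne terminus and expels Ph3Sn•, and it is trapped from the α face because the β face carries two syn-axial groups (C15 methyl, C9–OMOM).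

Step 26
Reactants: 33 allenyl ketone
Product: 34 2β-vinyl-2α-hydroxy-7α-allenyl trans-decalin
Conditions: CH2=CHMgBr, CeCl3, THF, −78 °C
Reagents that add atoms: vinylmagnesium bromide C=C[Mg]Br
Why: The organocerium adds 1,2 without enolising C7; axial approach is blocked by the syn-axial C8–OMOM and H10, so equatorial attack gives vinyl β-equatorial and OH α-axial.

Step 27
Reactants: 34 vinyl allenyl carbinol
Product: 37 ten-membered 2-ketone with (6E)-alkene and 5(16)-methylene, via potassium alkoxide 35 (not isolated), via potassium enolate 36 (not isolated)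
Conditions: KH, 18-crown-6, THF, 0 → 40 °C; then sat. NH4Cl, −78 °C
Reagents that add atoms: potassium hydride [K+].[H-] (potassium of 35 and 36 only)
Why: KH with 18-crown-6 turns the axial C2 hydroxyl into a bare potassium alkoxide, which undergoes the anion-accelerated [3,3] shift of the C4=C3–C2–C7–C6=C5 array through a chair transition state: C4 bonds to the central allene carbon C5, C2–C7 breaks, and the C2 enolate, the C6=C7 bond and the untouched C5=C16 bond appear together. The closest known reaction is the anionic oxy-Cope ring expansion of trans-1-vinyl-2-alkenylcyclohexanols to (E)-cyclodec-5-enones, run here with an allene as the second two-electron component as in the allenyl Cope rearrangement. The ten-membered ring is not closed by a cyclisation but arises by four-atom sigmatropic ring expansion of ring B, so no exo or endo closure mode applies. No stereocentre is created (C2 and C7 become trigonal); the one stereochemical outcome is the E geometry of C6=C7, set by the chair transition state in which C8 is pseudo-equatorial. The step needs bonding at the central allene carbon (only C5 can reach C4 in a six-atom array), E selectivity (the trans-diequatorial vinyl and allenyl groups on the rigid trans-decalin exclude the boat) and irreversibility (enolate formation). It also needs an inert periphery: the MOM, PMB and TBDPS ethers should not migrate to the alkoxide, and the axial C8–OMOM bond is gauche to C2–C7, which disfavours Grob fragmentation.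

Step 28
Reactants: 37 ketone
Product: 38 14α,20-diol
Conditions: DDQ, CH2Cl2/pH 7 buffer, 0 °C
Reagents that add atoms: none
Why: Oxidative cleavage of both PMB ethers; MOM and silyl ethers and the twisted diene are expected to survive.

Step 29
Reactants: 38 diol
Product: 39 20-tosylate
Conditions: TsCl, Et3N, DMAP (cat.), CH2Cl2, 0 °C
Reagents that add atoms: 4-toluenesulfonyl chloride Cc1ccc(S(Cl)(=O)=O)cc1
Why: Sulfonylation of the primary C20–OH over the hindered secondary C14–OH.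

Step 30
Reactants: 39 β-hydroxy ketone
Product: 40 14-acetate 2β-alcohol
Conditions: SmI2 (30 mol %), MeCHO (5 equiv), THF, −10 °C
Reagents that add atoms: acetaldehyde CC=O
Why: Evans–Tishchenko reduction: the samarium-bound hemiacetal of C14–OH with acetaldehyde delivers hydride to C2 through a six-membered transition state, giving the 1,3-anti relationship of C14–O and C2–O that the target has, with the C14 acetate formed in the same event.

Step 31
Reactants: 40 alcohol
Product: 41 2-isobutyrate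
Conditions: i-PrCOCl, pyridine, DMAP, CH2Cl2, 0 °C → rt
Reagents that add atoms: isobutyryl chloride CC(C)C(=O)Cl
Why: Acylation of the only free hydroxyl, run promptly so that the C14 acetate does not migrate.

Step 32
Reactants: 41 diene
Product: 42 6,7-epoxide (oxygen α at C7)
Conditions: mCPBA, NaHCO3, CH2Cl2, −20 °C
Reagents that add atoms: 3-chloroperbenzoic acid OOC(=O)c1cccc(Cl)c1
Why: Prilezhaev epoxidation of the strained E-alkene in preference to the 1,1-disubstituted alkene; attack on the outer face of C6=C7 in the conformation inherited from the chair transition state (the inner face points across the ring at C2) gives C7–O α.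

Step 33
Reactants: 42 vinyl epoxide
Product: 43 6α-chloro-7α-alcohol
Conditions: LiCl, AcOH, THF, rt
Reagents that add atoms: lithium chloride [Li+].[Cl-]
Why: Acid-assisted SN2 opening of the vinyl epoxide at the allylic carbon C6 with inversion, so chlorine and the C7 oxygen end up on the α face.

Step 34
Reactants: 43 chlorohydrin
Product: 44 7,19-diol
Conditions: HF·pyridine, pyridine, THF, 0 °C → rt
Reagents that add atoms: none
Why: Selective cleavage of the primary TBDPS ether; MOM ethers, esters, tosylate and chloride are stable to buffered HF.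

Step 35
Reactants: 44 diol
Product: 46 7,19-lactone, via lactol 45 (not isolated)
Conditions: TEMPO (cat.), PhI(OAc)2, CH2Cl2, rt
Reagents that add atoms: none
Why: Oxidative lactonisation of a 1,4-diol: the primary alcohol is oxidised to the aldehyde, which closes on C7–OH and is oxidised again; C9 is still MOM-protected, so only the C7 lactone can form.

Step 36
Reactants: 46 lactone
Product: 48 8,9,11,12-tetraol, via tetrakis(bromomethyl) ether 47 (not isolated)
Conditions: Me2BBr (8 equiv), CH2Cl2, −78 °C; then sat. NaHCO3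
Reagents that add atoms: bromodimethylborane CB(C)Br (bromine of 47 only)
Why: Lewis-acid cleavage of the four MOM ethers, tertiary ones included, at low temperature, where esters, lactone, tosylate and allylic chloride should persist.

Step 37
Reactants: 48 tetraol
Product: 49 9,12-diacetate
Conditions: Ac2O, pyridine, DMAP (cat.), CH2Cl2, 0 °C → rt
Reagents that add atoms: acetic anhydride CC(=O)OC(C)=O
Why: Acetylation of the two secondary hydroxyls; the tertiary C8–OH and C11–OH do not react under these conditions.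

Step 38
Reactants: 49 hydroxy tosylate
Product: 50 CNP0145565.1 (target)
Conditions: DBU, CH2Cl2, rt
Reagents that add atoms: none
Why: Intramolecular Williamson closure (3-exo-tet) of the C11 oxygen onto C20 gives the spiro-epoxide with retention at C11 (oxygen α, C20 β).

## Compound list

1 | benzoic acid | OC(=O)c1ccccc1 | starting material
2 | dilithium 1-carboxylatocyclohexa-2,5-dien-1-ide | [Li+].[Li+].[O-]C(=O)[C-]1C=CCC=C1 | intermediate
3 | 1-methylcyclohexa-2,5-diene-1-carboxylic acid | CC1(C(=O)O)C=CCC=C1 | intermediate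
4 | (1-methylcyclohexa-2,5-dien-1-yl)methanol | CC1(CO)C=CCC=C1 | intermediate
5 | tert-butyl[(1-methylcyclohexa-2,5-dien-1-yl)methoxy]diphenylsilane | CC1(CO[Si](c2ccccc2)(c3ccccc3)C(C)(C)C)C=CCC=C1 | intermediate
6 | 4-[(tert-butyldiphenylsilyloxy)methyl]-4-methylcyclohexa-2,5-dien-1-one | CC1(CO[Si](c2ccccc2)(c3ccccc3)C(C)(C)C)C=CC(=O)C=C1 | intermediate
7 | 4-[(TBDPS-oxy)methyl]-4-methyl-5-vinylcyclohex-2-en-1-one, vinyl cis to methyl (ring A: C12=O, C13=C14, C1, C10, C11) | CC(C)(C)[Si](c2ccccc2)(c3ccccc3)OC[C@@]1(C)C=CC(=O)C[C@@H]1C=C | intermediate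
8 | 13α,14α-epoxy ketone of 7 | CC(C)(C)[Si](c2ccccc2)(c3ccccc3)OC[C@@]1(C)[C@H]5O[C@H]5C(=O)C[C@@H]1C=C | intermediate
9 | lithium C11=C12 enolate of 8 | [Li+].CC(C)(C)[Si](c2ccccc2)(c3ccccc3)OC[C@@]1(C)[C@H]5O[C@H]5C([O-])=C[C@@H]1C=C | intermediate
10 | epoxy ketone with 11α-CH2OPMB (C20 trans to vinyl) | CC(C)(C)[Si](c2ccccc2)(c3ccccc3)OC[C@@]1(C)[C@H]5O[C@H]5C(=O)[C@@H](COCc4ccc(OC)cc4)[C@@H]1C=C | intermediate
11 | potassium C11=C12 enolate of 10 | [K+].CC(C)(C)[Si](c2ccccc2)(c3ccccc3)OC[C@@]1(C)[C@H]5O[C@H]5C([O-])=C(COCc4ccc(OC)cc4)[C@@H]1C=C | intermediate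
12 | epoxy ketone with 11α-OH and 11β-CH2OPMB | CC(C)(C)[Si](c2ccccc2)(c3ccccc3)OC[C@@]1(C)[C@H]5O[C@H]5C(=O)[C@](O)(COCc4ccc(OC)cc4)[C@@H]1C=C | intermediate
13 | C12 hydrazone of 12 | CC(C)(C)[Si](c2ccccc2)(c3ccccc3)OC[C@@]1(C)[C@H]5O[C@H]5C(=NN)[C@](O)(COCc4ccc(OC)cc4)[C@@H]1C=C | intermediate
14 | ring A 12-ene-11α,14α-diol | CC(C)(C)[Si](c2ccccc2)(c3ccccc3)OC[C@@]1(C)[C@@H](O)C=C[C@](O)(COCc4ccc(OC)cc4)[C@@H]1C=C | intermediate
15 | 14α-PMB ether of 14 | CC(C)(C)[Si](c2ccccc2)(c3ccccc3)OC[C@@]1(C)[C@@H](OCc5ccc(OC)cc5)C=C[C@](O)(COCc4ccc(OC)cc4)[C@@H]1C=C | intermediate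
16 | 12α,13α-epoxide of 15 | CC(C)(C)[Si](c2ccccc2)(c3ccccc3)OC[C@@]1(C)[C@@H](OCc5ccc(OC)cc5)[C@H]6O[C@H]6[C@](O)(COCc4ccc(OC)cc4)[C@@H]1C=C | intermediate
17 | ring A 11α,12α-diol, 14α-OPMB | CC(C)(C)[Si](c2ccccc2)(c3ccccc3)OC[C@@]1(C)[C@@H](OCc5ccc(OC)cc5)C[C@@H](O)[C@](O)(COCc4ccc(OC)cc4)[C@@H]1C=C | intermediate
18 | 11,12-bis-MOM ether of 17 | CC(C)(C)[Si](c2ccccc2)(c3ccccc3)OC[C@@]1(C)[C@@H](OCc5ccc(OC)cc5)C[C@@H](OCOC)[C@](OCOC)(COCc4ccc(OC)cc4)[C@@H]1C=C | intermediate
19 | ring A C2 primary alcohol | OC[C@@]1(C)[C@@H](OCc5ccc(OC)cc5)C[C@@H](OCOC)[C@](OCOC)(COCc4ccc(OC)cc4)[C@@H]1C=C | intermediate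
20 | ring A aldehyde (C2 = CHO; 14α-OPMB, 11α,12α-OMOM, 20-OPMB, 10β-vinyl) | O=C[C@@]1(C)[C@@H](OCc5ccc(OC)cc5)C[C@@H](OCOC)[C@](OCOC)(COCc4ccc(OC)cc4)[C@@H]1C=C | intermediate
21 | methyl (S)-3-hydroxy-2-methylpropanoate | OC[C@H](C)C(=O)OC | starting material
22 | methyl (S)-3-(tert-butyldiphenylsilyloxy)-2-methylpropanoate | CC(C)(C)[Si](c1ccccc1)(c1ccccc1)OC[C@H](C)C(=O)OC | intermediate
23 | tertiary carbinol bearing two CH2SiMe3 groups | CC(C)(C)[Si](c1ccccc1)(c1ccccc1)OC[C@H](C)C(O)(C[Si](C)(C)C)C[Si](C)(C)C | intermediate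
24 | tert-butyl{[(2R)-2-methyl-3-(trimethylsilylmethyl)but-3-en-1-yl]oxy}diphenylsilane | CC(C)(C)[Si](c1ccccc1)(c1ccccc1)OC[C@H](C)C(=C)C[Si](C)(C)C | intermediate
25 | homoallylic alcohol: ring A with C2H(OH)–C7H2–C8(=CH2)–C17 chain (C2 epimers) | OC(CC(=C)[C@@H](C)CO[Si](c6ccccc6)(c7ccccc7)C(C)(C)C)[C@@]1(C)[C@@H](OCc5ccc(OC)cc5)C[C@@H](OCOC)[C@](OCOC)(COCc4ccc(OC)cc4)[C@@H]1C=C | intermediate
26 | trans-decalin 8-en-2-ol (C2 epimers) | OC1[C@@]2(C)[C@@H](OCc5ccc(OC)cc5)C[C@@H](OCOC)[C@](OCOC)(COCc4ccc(OC)cc4)[C@@H]2C=C([C@@H](C)CO[Si](c6ccccc6)(c7ccccc7)C(C)(C)C)C1 | intermediate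
27 | trans-decalin 8-en-2-one | O=C1[C@@]2(C)[C@@H](OCc5ccc(OC)cc5)C[C@@H](OCOC)[C@](OCOC)(COCc4ccc(OC)cc4)[C@@H]2C=C([C@@H](C)CO[Si](c6ccccc6)(c7ccccc7)C(C)(C)C)C1 | intermediate
28 | 8α,9α-epoxy-2-one | O=C1[C@@]2(C)[C@@H](OCc5ccc(OC)cc5)C[C@@H](OCOC)[C@](OCOC)(COCc4ccc(OC)cc4)[C@@H]2[C@H]8O[C@@]8([C@@H](C)CO[Si](c6ccccc6)(c7ccccc7)C(C)(C)C)C1 | intermediate
29 | 8α,9β-dihydroxy-2-one | O=C1[C@@]2(C)[C@@H](OCc5ccc(OC)cc5)C[C@@H](OCOC)[C@](OCOC)(COCc4ccc(OC)cc4)[C@@H]2[C@H](O)[C@](O)([C@@H](C)CO[Si](c6ccccc6)(c7ccccc7)C(C)(C)C)C1 | intermediate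
30 | 8α,9β-bis-MOM 2-ketone | O=C1[C@@]2(C)[C@@H](OCc5ccc(OC)cc5)C[C@@H](OCOC)[C@](OCOC)(COCc4ccc(OC)cc4)[C@@H]2[C@H](OCOC)[C@](OCOC)([C@@H](C)CO[Si](c6ccccc6)(c7ccccc7)C(C)(C)C)C1 | intermediate
31 | C2=C7 trimethylsilyl enol ether of 30 | C[Si](C)(C)OC=1[C@@]2(C)[C@@H](OCc5ccc(OC)cc5)C[C@@H](OCOC)[C@](OCOC)(COCc4ccc(OC)cc4)[C@@H]2[C@H](OCOC)[C@](OCOC)([C@@H](C)CO[Si](c6ccccc6)(c7ccccc7)C(C)(C)C)C=1 | intermediate
32 | 7α-bromo 2-ketone | O=C1[C@@]2(C)[C@@H](OCc5ccc(OC)cc5)C[C@@H](OCOC)[C@](OCOC)(COCc4ccc(OC)cc4)[C@@H]2[C@H](OCOC)[C@](OCOC)([C@@H](C)CO[Si](c6ccccc6)(c7ccccc7)C(C)(C)C)[C@H]1Br | intermediate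
33 | 7α-(propa-1,2-dienyl) 2-ketone | O=C1[C@@]2(C)[C@@H](OCc5ccc(OC)cc5)C[C@@H](OCOC)[C@](OCOC)(COCc4ccc(OC)cc4)[C@@H]2[C@H](OCOC)[C@](OCOC)([C@@H](C)CO[Si](c6ccccc6)(c7ccccc7)C(C)(C)C)[C@H]1C=C=C | intermediate
34 | trans-decalin with 2β-vinyl, 2α-OH and 7α-allenyl (key-step precursor) | C=C[C@]1(O)[C@@]2(C)[C@@H](OCc5ccc(OC)cc5)C[C@@H](OCOC)[C@](OCOC)(COCc4ccc(OC)cc4)[C@@H]2[C@H](OCOC)[C@](OCOC)([C@@H](C)CO[Si](c6ccccc6)(c7ccccc7)C(C)(C)C)[C@H]1C=C=C | intermediate
35 | potassium 2-alkoxide of 34 | [K+].C=C[C@]1([O-])[C@@]2(C)[C@@H](OCc5ccc(OC)cc5)C[C@@H](OCOC)[C@](OCOC)(COCc4ccc(OC)cc4)[C@@H]2[C@H](OCOC)[C@](OCOC)([C@@H](C)CO[Si](c6ccccc6)(c7ccccc7)C(C)(C)C)[C@H]1C=C=C | intermediate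
36 | potassium C2=C3 enolate of 37 | [K+].C1C=C([O-])[C@@]2(C)[C@@H](OCc5ccc(OC)cc5)C[C@@H](OCOC)[C@](OCOC)(COCc4ccc(OC)cc4)[C@@H]2[C@H](OCOC)[C@](OCOC)([C@@H](C)CO[Si](c6ccccc6)(c7ccccc7)C(C)(C)C)/C=C/C1=C | intermediate
37 | ten-membered 2-ketone, (6E)-ene, 5(16)-methylene (key-step product) | C1CC(=O)[C@@]2(C)[C@@H](OCc5ccc(OC)cc5)C[C@@H](OCOC)[C@](OCOC)(COCc4ccc(OC)cc4)[C@@H]2[C@H](OCOC)[C@](OCOC)([C@@H](C)CO[Si](c6ccccc6)(c7ccccc7)C(C)(C)C)/C=C/C1=C | intermediate
38 | 14α,20-diol of 37 | C1CC(=O)[C@@]2(C)[C@@H](O)C[C@@H](OCOC)[C@](OCOC)(CO)[C@@H]2[C@H](OCOC)[C@](OCOC)([C@@H](C)CO[Si](c6ccccc6)(c7ccccc7)C(C)(C)C)/C=C/C1=C | intermediate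
39 | 20-tosylate, 14α-OH, 2-ketone | C1CC(=O)[C@@]2(C)[C@@H](O)C[C@@H](OCOC)[C@](OCOC)(COS(=O)(=O)c4ccc(C)cc4)[C@@H]2[C@H](OCOC)[C@](OCOC)([C@@H](C)CO[Si](c6ccccc6)(c7ccccc7)C(C)(C)C)/C=C/C1=C | intermediate
40 | 14α-acetate, 2β-alcohol | C1C[C@H](O)[C@@]2(C)[C@@H](OC(C)=O)C[C@@H](OCOC)[C@](OCOC)(COS(=O)(=O)c4ccc(C)cc4)[C@@H]2[C@H](OCOC)[C@](OCOC)([C@@H](C)CO[Si](c6ccccc6)(c7ccccc7)C(C)(C)C)/C=C/C1=C | intermediate
41 | 2β-isobutyrate, 14α-acetate diene | C1C[C@H](OC(=O)C(C)C)[C@@]2(C)[C@@H](OC(C)=O)C[C@@H](OCOC)[C@](OCOC)(COS(=O)(=O)c4ccc(C)cc4)[C@@H]2[C@H](OCOC)[C@](OCOC)([C@@H](C)CO[Si](c6ccccc6)(c7ccccc7)C(C)(C)C)/C=C/C1=C | intermediate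
42 | 6,7-epoxide (trans; oxygen α at C7) | C=C1CC[C@H](OC(=O)C(C)C)[C@@]2(C)[C@@H](OC(C)=O)C[C@@H](OCOC)[C@](OCOC)(COS(=O)(=O)c4ccc(C)cc4)[C@@H]2[C@H](OCOC)[C@](OCOC)([C@@H](C)CO[Si](c6ccccc6)(c7ccccc7)C(C)(C)C)[C@H]3O[C@H]13 | intermediate
43 | 6α-chloro-7α-alcohol | C=C1CC[C@H](OC(=O)C(C)C)[C@@]2(C)[C@@H](OC(C)=O)C[C@@H](OCOC)[C@](OCOC)(COS(=O)(=O)c4ccc(C)cc4)[C@@H]2[C@H](OCOC)[C@](OCOC)([C@@H](C)CO[Si](c6ccccc6)(c7ccccc7)C(C)(C)C)[C@@H](O)[C@H]1Cl | intermediate
44 | 6α-chloro-7α,19-diol | C=C1CC[C@H](OC(=O)C(C)C)[C@@]2(C)[C@@H](OC(C)=O)C[C@@H](OCOC)[C@](OCOC)(COS(=O)(=O)c4ccc(C)cc4)[C@@H]2[C@H](OCOC)[C@](OCOC)([C@@H](C)CO)[C@@H](O)[C@H]1Cl | intermediate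
45 | 7,19-lactol | C=C1CC[C@H](OC(=O)C(C)C)[C@@]2(C)[C@@H](OC(C)=O)C[C@@H](OCOC)[C@](OCOC)(COS(=O)(=O)c4ccc(C)cc4)[C@@H]2[C@H](OCOC)[C@]2(OCOC)[C@@H](C)C(O)O[C@H]2[C@H]1Cl | intermediate
46 | 7,19-lactone with MOM ethers at C8, C9, C11, C12 | C=C1CC[C@H](OC(=O)C(C)C)[C@@]2(C)[C@@H](OC(C)=O)C[C@@H](OCOC)[C@](OCOC)(COS(=O)(=O)c4ccc(C)cc4)[C@@H]2[C@H](OCOC)[C@]2(OCOC)[C@@H](C)C(=O)O[C@H]2[C@H]1Cl | intermediate
47 | tetrakis(bromomethyl) ether of 48 | C=C1CC[C@H](OC(=O)C(C)C)[C@@]2(C)[C@@H](OC(C)=O)C[C@@H](OCBr)[C@](OCBr)(COS(=O)(=O)c4ccc(C)cc4)[C@@H]2[C@H](OCBr)[C@]2(OCBr)[C@@H](C)C(=O)O[C@H]2[C@H]1Cl | intermediate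
48 | lactone 8α,9β,11α,12α-tetraol 20-tosylate | C=C1CC[C@H](OC(=O)C(C)C)[C@@]2(C)[C@@H](OC(C)=O)C[C@@H](O)[C@](O)(COS(=O)(=O)c4ccc(C)cc4)[C@@H]2[C@H](O)[C@]2(O)[C@@H](C)C(=O)O[C@H]2[C@H]1Cl | intermediate
49 | 9,12,14-triacetate 2-isobutyrate 11-hydroxy 20-tosylate | C=C1CC[C@H](OC(=O)C(C)C)[C@@]2(C)[C@@H](OC(C)=O)C[C@@H](OC(C)=O)[C@](O)(COS(=O)(=O)c4ccc(C)cc4)[C@@H]2[C@H](OC(C)=O)[C@]2(O)[C@@H](C)C(=O)O[C@H]2[C@H]1Cl | intermediate
50 | CNP0145565.1 | C=C1CC[C@H](OC(=O)C(C)C)[C@@]2(C)[C@@H](OC(C)=O)C[C@@H](OC(C)=O)[C@]3(CO3)[C@@H]2[C@H](OC(C)=O)[C@]2(O)[C@@H](C)C(=O)O[C@H]2[C@H]1Cl | target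

## Step count and risks

Total: 38 steps. Longest linear sequence: 36 steps (steps 1–15 and 18–38 from benzoic acid); the allylsilane branch is steps 16–17.

**Step 27 (key step).** The alkoxide may decompose by base-induced isomerisation of the allene before it rearranges, or rearrange through a boat and lose the E geometry. The fallback replaces the allene by a vinyl group and adds C16 afterwards. It sets out from ketone 30: its lithium enolate is added to phenyl vinyl sulfoxide to give the β-keto sulfoxide adduct F1, and thermolysis (PhMe, 110 °C) gives the 7α-vinyl ketone F2. CH2=CHMgBr/CeCl3 then gives the 2,7-divinyl carbinol F3. KH/18-crown-6 effects the standard divinyl anionic oxy-Cope expansion to the (6E)-cyclodecenone F4, in which C5 is CH2. Allylic oxidation at C5, the only allylic CH2 (SeO2/t-BuOOH, then Dess–Martin periodinane), gives the 5-oxo enone F5. Ph3P=CH2 methylenates the enone carbonyl in preference to the hindered C2 ketone and returns to 37.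

**Step 25.** Chain transfer from the hindered α-keto radical to the stannane may be slow, so that reduction of the bromide or allene/alkyne scrambling takes over. The fallback builds the allene by an ionic elimination. It sets out from ketone 30: aldol addition of its lithium enolate to 2-(trimethylsilyl)prop-2-enal gives the β-hydroxy vinylsilane F6. CH2=CHMgBr/CeCl3 gives the diol F7, and MsCl/Et3N mesylates only the secondary allylic hydroxyl to give F8. Bu4NF then induces β-elimination of silicon and mesylate to the terminal allene and returns to 34.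

**Step 32.** Facial selectivity on the flexible ten-membered ring may be poor, and the exocyclic alkene may be epoxidised in competition. The fallback lets the C19 carboxylate deliver the C7 oxygen. It sets out from 41: HF·pyridine gives the C19 alcohol F9, and TEMPO/PhI(OAc)2 in MeCN/H2O gives the carboxylic acid F10. Chlorolactonisation (1,3-dichloro-5,5-dimethylhydantoin, tertiary-amine catalyst) adds chlorine to C6 and the tethered carboxylate to C7 in anti fashion and returns to 46, bypassing steps 32–35.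

Further compounds
F1 | step 27 | sulfoxide adduct: 30 carrying 7α-CH2CH2S(O)Ph | O=C1[C@@]2(C)[C@@H](OCc5ccc(OC)cc5)C[C@@H](OCOC)[C@](OCOC)(COCc4ccc(OC)cc4)[C@@H]2[C@H](OCOC)[C@](OCOC)([C@@H](C)CO[Si](c6ccccc6)(c7ccccc7)C(C)(C)C)[C@H]1CCS(=O)c8ccccc8
F2 | step 27 | 7α-vinyl 2-ketone | O=C1[C@@]2(C)[C@@H](OCc5ccc(OC)cc5)C[C@@H](OCOC)[C@](OCOC)(COCc4ccc(OC)cc4)[C@@H]2[C@H](OCOC)[C@](OCOC)([C@@H](C)CO[Si](c6ccccc6)(c7ccccc7)C(C)(C)C)[C@H]1C=C
F3 | step 27 | 2β,7α-divinyl decalin-2α-ol | C=C[C@]1(O)[C@@]2(C)[C@@H](OCc5ccc(OC)cc5)C[C@@H](OCOC)[C@](OCOC)(COCc4ccc(OC)cc4)[C@@H]2[C@H](OCOC)[C@](OCOC)([C@@H](C)CO[Si](c6ccccc6)(c7ccccc7)C(C)(C)C)[C@H]1C=C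
F4 | step 27 | ten-membered (6E)-en-2-one with C5H2 | C1CC(=O)[C@@]2(C)[C@@H](OCc5ccc(OC)cc5)C[C@@H](OCOC)[C@](OCOC)(COCc4ccc(OC)cc4)[C@@H]2[C@H](OCOC)[C@](OCOC)([C@@H](C)CO[Si](c6ccccc6)(c7ccccc7)C(C)(C)C)/C=C/C1
F5 | step 27 | ten-membered (6E)-ene-2,5-dione | C1CC(=O)[C@@]2(C)[C@@H](OCc5ccc(OC)cc5)C[C@@H](OCOC)[C@](OCOC)(COCc4ccc(OC)cc4)[C@@H]2[C@H](OCOC)[C@](OCOC)([C@@H](C)CO[Si](c6ccccc6)(c7ccccc7)C(C)(C)C)/C=C/C1=O
F6 | step 25 | aldol adduct: 30 carrying 7α-CH(OH)C(SiMe3)=CH2 | O=C1[C@@]2(C)[C@@H](OCc5ccc(OC)cc5)C[C@@H](OCOC)[C@](OCOC)(COCc4ccc(OC)cc4)[C@@H]2[C@H](OCOC)[C@](OCOC)([C@@H](C)CO[Si](c6ccccc6)(c7ccccc7)C(C)(C)C)[C@H]1C(O)C(=C)[Si](C)(C)C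
F7 | step 25 | 2β-vinyl-2α-ol with 7α-CH(OH)C(SiMe3)=CH2 | C=C[C@]1(O)[C@@]2(C)[C@@H](OCc5ccc(OC)cc5)C[C@@H](OCOC)[C@](OCOC)(COCc4ccc(OC)cc4)[C@@H]2[C@H](OCOC)[C@](OCOC)([C@@H](C)CO[Si](c6ccccc6)(c7ccccc7)C(C)(C)C)[C@H]1C(O)C(=C)[Si](C)(C)C
F8 | step 25 | secondary mesylate of F7 | C=C[C@]1(O)[C@@]2(C)[C@@H](OCc5ccc(OC)cc5)C[C@@H](OCOC)[C@](OCOC)(COCc4ccc(OC)cc4)[C@@H]2[C@H](OCOC)[C@](OCOC)([C@@H](C)CO[Si](c6ccccc6)(c7ccccc7)C(C)(C)C)[C@H]1C(OS(C)(=O)=O)C(=C)[Si](C)(C)C
F9 | step 32 | C19 alcohol of 41 | C1C[C@H](OC(=O)C(C)C)[C@@]2(C)[C@@H](OC(C)=O)C[C@@H](OCOC)[C@](OCOC)(COS(=O)(=O)c4ccc(C)cc4)[C@@H]2[C@H](OCOC)[C@](OCOC)([C@@H](C)CO)/C=C/C1=C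
F10 | step 32 | C19 carboxylic acid | C1C[C@H](OC(=O)C(C)C)[C@@]2(C)[C@@H](OC(C)=O)C[C@@H](OCOC)[C@](OCOC)(COS(=O)(=O)c4ccc(C)cc4)[C@@H]2[C@H](OCOC)[C@](OCOC)([C@@H](C)C(=O)O)/C=C/C1=C
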